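The earlier runs and the new flask stem from a simulated flask on assumed constants; the scatter is artificial.

I started from the target, which grew at a fairly even pace in both runs once the first minutes had passed.

the same everywhere: substrate 0.50 M (fed, over 25 min)

| flask | free catalyst | impurity | remark | time |
|---|---|---|---|---|
| green | 1 mM | 0.14 mM | the very flask that is asked about, followed so far; the fed solution adds 0.25 times the starting volume |  |
| amber | 1 mM | 0.21 mM | run made earlier; the fed solution adds 0.25 times the starting volume |  |
| flask | 1.0 mM | 0.14 mM | the fed solution adds 0.25 times the starting volume | 25 min |

| run | time / min | target / % | substrate / % |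
|---|---|---|---|
| green | 3.00 | 3.4 | 8.2 |
| green | 6.00 | 10.0 | 13.9 |
| green | 10.0 | 16.7 | 21.2 |
| green | 12.0 | 21.7 | 25.5 |
| amber | 1.33 | 0.8 | 3.9 |
| amber | 3.00 | 2.9 | 8.5 |
| amber | 8.00 | 13.4 | 19.7 |
| amber | 20.0 | 37.7 | 41.5 |

(scatter of a reading: 0.5 percentage points)

- percentages count the substrate that a species holds: one spent catalyst B counts as two
- every charge counts on the volume at the start, and the solution that is fed holds the whole dose
- steps that have been proposed: catalyst intermediate B -> free catalyst + target; substrate + free catalyst -> catalyst intermediate A; catalyst intermediate A + target -> spent catalyst B; target + free catalyst <-> isomer of the product + free catalyst; free catalyst + impurity -> spent catalyst A; catalyst intermediate A <-> catalyst intermediate B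
- percentages count the whole charge, also what has not yet gone in

- concentration of target at 25 min, in M
- concentration of substrate at 25 min, in M

An even pace invited me to count catalyst rounds. The proposed steps turn free catalyst and impurity into spent catalyst A, so I took the impurity as a catalyst poison, one for one. That left 0.790 mM of working catalyst in the amber run and 0.860 mM in the green flask. This was an assumption: at 3.00 min the two runs differed by 0.5 percentage points in target, against a scatter of 0.5 points.

Between 8.00 min and 20.0 min, the amber target rose by 24 points. That gave 4.68 s as a reading of the turnover time τ, the working catalyst divided by the rate of forming target; it is the inverse of the turnover frequency.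

The green flask stood at 21.7% at 12.0 min. So the remaining 13.0 min at this τ, with the volume grown by the factor 1.25, gave me 0.201 M of target and 0.199 M of substrate.

The forecast said 0.194 M and 0.2 M, since “target forms at a nearly constant rate”; its target lay below mine.

The flask gave 0.206 M of target and 0.189 M of substrate, so the forecast held.

    catalyst intermediate B → free catalyst + target (k = 0.479 s⁻¹)
    substrate + free catalyst → catalyst intermediate A (k = 14.1 M⁻¹ s⁻¹)
    catalyst intermediate A + target → spent catalyst B (k = 2.85 × 10⁻⁴ M⁻¹ s⁻¹)
    target + free catalyst ⇌ isomer of the product + free catalyst, rate k4*[free catalyst]*[target] forward; the back reaction follows from the equilibrium constant (K = 1.21, k = 0.291 M⁻¹ s⁻¹)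
    free catalyst + impurity → spent catalyst A (k = 167 M⁻¹ s⁻¹)
    catalyst intermediate A ⇌ catalyst intermediate B (K = 1.23, k = 5.32 s⁻¹)

The backward run from catalyst intermediate B to catalyst intermediate A was the largest single effect on the target in this flask, which held 0.206 M against 0.287 M in the same run without that backward run. Impurity, which had turned 14.0% of the catalyst into spent catalyst A by 25.0 min, was a smaller part of the reason, with 0.234 M of target in the same run without that conversion. A neighbour flask charged with 2.4 × 10⁻⁴ M of impurity had 0.100 mM less working catalyst, so τ predicted 0.0256 M less target over 25 min. That neighbour held 0.185 M, which is 0.0210 M less than this flask.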